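The data are simulated for an exercise, and the scatter is random.

At 1.5 h, the time you want read, we expect X still solid in this flask, although green's solid stood at 0% by that time.

| flask | X | E | remark | time |
|---|---|---|---|---|
| green | 1 M | 2.25 M | run made earlier |  |
| blue | 2.2 M | 2.25 M | run made earlier |  |
| flask | 1.5 M | 2.25 M |  | 1.5 h |

| run | time / min | X / % | Q / % |
|---|---|---|---|
| green | 25.0 | 38 | 9 |
| green | 50.0 | 9 | 12 |
| green | 60.0 | 3 | 13 |
| green | 90.0 | 0 | 12 |
| blue | 12.0 | 86 | 5 |
| blue | 30.0 | 69 | 2 |
| blue | 60.0 | 55 | 6 |
| blue | 90.0 | 50 | 5 |

(scatter of a reading: 2 percentage points)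

- given per volume of solution although it is solid: X
- at the start none of X is in solution

- X at 1.5 h, in percent of the X charged (only what is still solid)
- Q at 1.5 h, in percent of the X charged
- D at 1.5 h, in percent of the X charged
- L at 1.5 h, in percent of the X charged

Blue has nearly stopped by 90.0 min with 50% of its X still solid, and we assume that its E is spent by then. Its E charge over the X it lost gives 2.05; call this the E price, the E spent per X that leaves the solid. It is a reading and carries that scatter. Green had 2.25 E per X charged, more than the price, and its solid did reach 0%. Freezing the price, the E in this flask pays for 73.3% of its X, less than the whole charge. So E is the limiting reagent, and we reckon on 26.7% still solid.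

The forecast rests on the same ground, “at about two E per X reacted”, and gives X 27%, Q 7%, D 55% and L 11%.

The flask gives X 25.1%, Q 9.13%, D 1.48% and L 16.6%.

    D → Z (k = 0.0820 min⁻¹)
    E + D → L (k = 0.130 L mol⁻¹ min⁻¹)
    E + Q → D (k = 0.120 L mol⁻¹ min⁻¹)
    E + L → J (k = 0.0170 L mol⁻¹ min⁻¹)
    X ⇌ G, rate k5*(cs5 - [G]) while solid is left; crystals form when [G] > cs5 (solubility = 0.260 M, k = 0.190 min⁻¹)
    G + E → Q (k = 0.0750 L mol⁻¹ min⁻¹)

Per X out of the solid, this flask used 1.92 E, with 3.9% of its E left, against our price of 2.05. The forecast parts from the flask on D: the step D → Z, taken by itself, halves D in 8.45 min, and the reading comes ten times later than that. At that hour this flask holds Z at 21.0% of the X charged and D at 1.48%.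

In a neighbour flask with 0.60 M of X, the price pays for 183% of its X, over the whole charge, so we expect the solid gone. That flask computes to X 0%, with 22% of its E left.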